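**Retrosynthetic overview** (cembrane numbering: C1 bears the isopropyl group, C4 the CO2Me, C7 the OAc, C8 the methyl and the lactone oxygen, C12 is the lactone α-carbon, C20 the lactone carbonyl)

1. The 14-membered ring is closed last at C3=C4 by intramolecular Horner–Wadsworth–Emmons olefination; C1–C14 comes from a Negishi coupling of a core alkylzinc with a (Z)-β-iodo enal.
2. The seven-membered lactone (O–C8–C9–C10–C11=C12–C20) is treated as the Baeyer–Villiger homologue of a 2-cyclohexenone: a temporary C8–C20 bond, absent from the target, is later cleaved by oxygen insertion with retention at C8.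
3. That cyclohexenone is made in one operation from an acyclic α-methyl β-keto ester and acrolein: asymmetric Michael addition (C8–C9), then aldol condensation (C11=C12).
4. Enabling feature: C8 and C12 both hang on the lactone C20(=O)–O unit; without the ring oxygen they are the α- and α′-carbons of one ketone, a 1,3-dinucleophile that the C3 enal (C9–C11) bridges. The ester on C8 (the future C7) makes C8–H the most acidic site and leaves C12 as the only enolisable position.
5. Ring order: six-membered carbocycle (step 2), seven-membered lactone (step 9), 14-membered carbocycle (step 16); C7 is set by reagent-controlled allylboration (step 5).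

Key step: step 2

Remark: the quinidine-series catalyst is assumed to give the (R)-adduct in step 2; if the sense of induction is the opposite, the quinine-series pseudoenantiomer is used instead.

**Route**

Step 1
Reactants: 1 ethyl 2-methyl-3-oxobutanoate; 2 tert-butyl(2-iodoethoxy)dimethylsilane
Product: 4 ethyl 6-[(tert-butyldimethylsilyl)oxy]-2-methyl-3-oxohexanoate (racemic), via sodium lithium dianion 3 (not isolated)
Conditions: NaH, THF, 0 °C; n-BuLi, 0 °C; then 2, 0 to 25 °C
Reagents that add atoms: none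
Why: The terminal carbanion of the acetoacetate dianion is the more nucleophilic site and should be alkylated selectively by the primary iodide (dianion γ-alkylation), installing C13–C14 with an oxygen handle.

Step 2
Reactants: 4 ethyl 6-[(tert-butyldimethylsilyl)oxy]-2-methyl-3-oxohexanoate; 5 acrolein
Product: 7 ethyl (1R)-3-{2-[(tert-butyldimethylsilyl)oxy]ethyl}-1-methyl-2-oxocyclohex-3-ene-1-carboxylate, via Michael adduct 6 (not isolated)
Conditions: 9-O-(9-phenanthryl)cupreidine (10 mol %), CH2Cl2, −24 °C; then Bn2NH·CF3CO2H (30 mol %), toluene, 60 °C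
Reagents that add atoms: none
Why: The bifunctional 6′-hydroxy cinchona base deprotonates the doubly activated C8–H of 4 and delivers the hydrogen-bonded enolate to acrolein (Michael addition, C8–C9); the ammonium salt then promotes aldol condensation of the C12 methylene with the tethered aldehyde to give C11=C12. The closest known reaction type is the organocatalytic Michael/aldol-condensation annulation of β-keto esters with enals to cyclohexenones, together with cinchona-catalysed additions of α-substituted β-keto esters to acrolein. The six-membered ring closes by a 6-(enolendo)-exo-trig aldol addition followed by dehydration, and because C20 and C10 are both ring members the C11=C12 geometry is fixed. The quaternary C8 stereocentre is set by the catalyst, which shields one enolate face, and it cannot epimerise afterwards because it bears no hydrogen. The step needs reaction at C8 rather than C12 in the Michael stage and at C12 in the aldol stage: the acidity gap of several pKa units between the β-dicarbonyl methine and the α′-methylene secures the first, and the quaternary nature of C8 after addition secures the second. The mild ammonium salt is chosen so that the silyl ether should survive and retro-Michael cleavage should not set in.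

Step 3
Reactants: 7 ethyl (1R)-3-{2-[(tert-butyldimethylsilyl)oxy]ethyl}-1-methyl-2-oxocyclohex-3-ene-1-carboxylate
Product: 8 (6S)-2-{2-[(tert-butyldimethylsilyl)oxy]ethyl}-6-(hydroxymethyl)-6-methylcyclohex-2-en-1-ol (both C1 epimers)
Conditions: LiAlH4, Et2O, 0 °C
Reagents that add atoms: none
Why: LiAlH4 should reduce the neopentylic ester to the primary alcohol and the enone carbonyl by 1,2-addition; the new ring carbinol centre is erased in step 4.

Step 4
Reactants: 8 (6S)-2-{2-[(tert-butyldimethylsilyl)oxy]ethyl}-6-(hydroxymethyl)-6-methylcyclohex-2-en-1-ol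
Product: 9 (1S)-3-{2-[(tert-butyldimethylsilyl)oxy]ethyl}-1-methyl-2-oxocyclohex-3-ene-1-carbaldehyde
Conditions: Dess–Martin periodinane, pyridine, CH2Cl2, 25 °C
Reagents that add atoms: none
Why: Dess–Martin oxidation should convert both the allylic and the neopentylic alcohol to carbonyls under non-basic conditions, so the non-enolisable β-keto aldehyde is not exposed to retro-Claisen cleavage.

Step 5
Reactants: 9 (1S)-3-{2-[(tert-butyldimethylsilyl)oxy]ethyl}-1-methyl-2-oxocyclohex-3-ene-1-carbaldehyde
Product: 11 (6S)-2-{2-[(tert-butyldimethylsilyl)oxy]ethyl}-6-[(1R)-1-hydroxybut-3-en-1-yl]-6-methylcyclohex-2-en-1-one, via borinate ester 10 (not isolated)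
Conditions: (+)-Ipc2B(allyl) (from (−)-α-pinene), Et2O, −78 °C; then HOCH2CH2NH2, 25 °C
Reagents that add atoms: (+)-B-allyldiisopinocampheylborane, C=CCB([C@H]1C[C@H]2C[C@@H]([C@@H]1C)C2(C)C)[C@H]1C[C@H]2C[C@@H]([C@@H]1C)C2(C)C
Why: Asymmetric allylboration through a closed chair transition state should add allyl to the aldehyde only (the hindered conjugated ketone is far less reactive), and the isopinocampheyl groups should set C7 as (R) under reagent control.

Step 6
Reactants: 11 (6S)-2-{2-[(tert-butyldimethylsilyl)oxy]ethyl}-6-[(1R)-1-hydroxybut-3-en-1-yl]-6-methylcyclohex-2-en-1-one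
Product: 12 (1R)-1-[(1S)-3-{2-[(tert-butyldimethylsilyl)oxy]ethyl}-1-methyl-2-oxocyclohex-3-en-1-yl]but-3-en-1-yl acetate
Conditions: Ac2O, Et3N, DMAP (cat.), CH2Cl2, 25 °C
Reagents that add atoms: acetic anhydride, CC(=O)OC(C)=O
Why: DMAP-catalysed acylation installs the C7 acetate of the target and protects the carbinol before the oxidations that follow.

Step 7
Reactants: 12 (1R)-1-[(1S)-3-{2-[(tert-butyldimethylsilyl)oxy]ethyl}-1-methyl-2-oxocyclohex-3-en-1-yl]but-3-en-1-yl acetate
Product: 14 (1R)-1-[(1S)-3-{2-[(tert-butyldimethylsilyl)oxy]ethyl}-1-methyl-2-oxocyclohex-3-en-1-yl]-3-hydroxypropyl acetate, via aldehyde 13 (not isolated)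
Conditions: O3, CH2Cl2, −78 °C; PPh3; then NaBH(OAc)3, AcOH, 25 °C
Reagents that add atoms: ozone, [O-][O+]=O
Why: Ozone should cleave the electron-rich terminal alkene much faster than the conjugated trisubstituted enone alkene, and NaBH(OAc)3 reduces the aldehyde but not the ketone, so C5 reaches the alcohol level without exposing the β-acetoxy aldehyde to base.

Step 8
Reactants: 14 (1R)-1-[(1S)-3-{2-[(tert-butyldimethylsilyl)oxy]ethyl}-1-methyl-2-oxocyclohex-3-en-1-yl]-3-hydroxypropyl acetate
Product: 15 (1R)-3-bromo-1-[(1S)-3-{2-[(tert-butyldimethylsilyl)oxy]ethyl}-1-methyl-2-oxocyclohex-3-en-1-yl]propyl acetate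
Conditions: CBr4, PPh3, CH2Cl2, 0 °C
Reagents that add atoms: tetrabromomethane, BrC(Br)(Br)Br
Why: Appel bromination should convert the primary alcohol to a bromide that is inert to peracid, leaving the acetate and silyl ether untouched.

Step 9
Reactants: 15 (1R)-3-bromo-1-[(1S)-3-{2-[(tert-butyldimethylsilyl)oxy]ethyl}-1-methyl-2-oxocyclohex-3-en-1-yl]propyl acetate
Product: 16 (1R)-3-bromo-1-[(2S)-6-{2-[(tert-butyldimethylsilyl)oxy]ethyl}-2-methyl-7-oxo-2,3,4,7-tetrahydrooxepin-2-yl]propyl acetate
Conditions: mCPBA, CH2Cl2, 0 to 25 °C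
Reagents that add atoms: 3-chloroperoxybenzoic acid, OOC(=O)c1cccc(Cl)c1
Why: In this Baeyer–Villiger oxidation the fully substituted C8 should migrate in preference to the vinylic C12 and with retention, as α′,α′-disubstituted cyclohexenones (for example 4,4-dimethyl-1-en-3-one A rings of triterpenoids) give unsaturated ε-lactones, while the electron-poor enone alkene, the bromide, the acetate and the silyl ether should resist the peracid.

Step 10
Reactants: 16 (1R)-3-bromo-1-[(2S)-6-{2-[(tert-butyldimethylsilyl)oxy]ethyl}-2-methyl-7-oxo-2,3,4,7-tetrahydrooxepin-2-yl]propyl acetate; 17 methyl 2-(diethoxyphosphoryl)acetate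
Product: 18 methyl (5R)-5-acetoxy-5-[(2S)-6-{2-[(tert-butyldimethylsilyl)oxy]ethyl}-2-methyl-7-oxo-2,3,4,7-tetrahydrooxepin-2-yl]-2-(diethoxyphosphoryl)pentanoate (both C2 epimers)
Conditions: NaH, 17 (excess), NaI (cat.), THF/DMF, 50 °C
Reagents that add atoms: none
Why: SN2 alkylation of the sodium phosphonoacetate by the primary bromide attaches C4 with its ester and phosphonate; the excess of soft nucleophile suppresses dialkylation and should not add to the α-substituted unsaturated lactone.

Step 11
Reactants: 18 methyl (5R)-5-acetoxy-5-[(2S)-6-{2-[(tert-butyldimethylsilyl)oxy]ethyl}-2-methyl-7-oxo-2,3,4,7-tetrahydrooxepin-2-yl]-2-(diethoxyphosphoryl)pentanoate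
Product: 19 methyl (5R)-5-acetoxy-5-[(2S)-6-(2-bromoethyl)-2-methyl-7-oxo-2,3,4,7-tetrahydrooxepin-2-yl]-2-(diethoxyphosphoryl)pentanoate
Conditions: Ph3PBr2, CH2Cl2, 25 °C
Reagents that add atoms: dibromotriphenylphosphorane, BrP(Br)(c1ccccc1)(c1ccccc1)c1ccccc1
Why: Dibromotriphenylphosphorane converts a primary tert-butyldimethylsilyl ether directly to the bromide through an oxyphosphonium ion, so a free 2-hydroxyethyl group that could translactonise onto C20 is never formed.

Step 12
Reactants: 20 3-methylbut-1-yne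
Product: 22 4-methylpent-2-yn-1-ol, via lithium acetylide 21 (not isolated)
Conditions: n-BuLi, THF, −78 °C; (CH2O)n, −78 to 25 °C
Reagents that add atoms: formaldehyde (as paraformaldehyde), C=O
Why: Addition of the lithium acetylide to formaldehyde gives the propargylic alcohol.

Step 13
Reactants: 22 4-methylpent-2-yn-1-ol
Product: 24 (Z)-3-iodo-4-methylpent-2-en-1-ol, via cyclic vinylalanate 23 (not isolated)
Conditions: NaAlH2(OCH2CH2OCH3)2, Et2O, 0 °C; then I2, THF, −78 to 0 °C
Reagents that add atoms: iodine, II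
Why: Hydroxyl-directed trans-hydroalumination places aluminium at C3 cis to the CH2O group in a five-membered alanate, and iodinolysis with retention should give the (Z)-3-iodo allylic alcohol, which fixes the C1=C2 geometry of the target.

Step 14
Reactants: 24 (Z)-3-iodo-4-methylpent-2-en-1-ol
Product: 25 (Z)-3-iodo-4-methylpent-2-enal
Conditions: MnO2, CH2Cl2, 25 °C
Reagents that add atoms: none
Why: MnO2 oxidises the allylic alcohol selectively to the enal without touching the vinyl iodide.

Step 15
Reactants: 19 methyl (5R)-5-acetoxy-5-[(2S)-6-(2-bromoethyl)-2-methyl-7-oxo-2,3,4,7-tetrahydrooxepin-2-yl]-2-(diethoxyphosphoryl)pentanoate; 25 (Z)-3-iodo-4-methylpent-2-enal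
Product: 27 methyl (5R)-5-acetoxy-2-(diethoxyphosphoryl)-5-{(2S)-2-methyl-7-oxo-6-[(3E)-5-oxo-3-(propan-2-yl)pent-3-en-1-yl]-2,3,4,7-tetrahydrooxepin-2-yl}pentanoate, via alkylzinc bromide 26 (not isolated)
Conditions: Zn dust, LiCl, THF, 50 °C; then 25, PdCl2(dppf) (5 mol %), 25 °C
Reagents that add atoms: none
Why: LiCl-assisted zinc insertion into the primary bromide gives an ester-tolerant alkylzinc that should undergo Negishi coupling with the activated β-iodo enal with retention of alkene geometry, forming C1–C14, while the weakly basic organozinc leaves the aldehyde and the phosphonoacetate C–H intact.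

Step 16
Reactants: 27 methyl (5R)-5-acetoxy-2-(diethoxyphosphoryl)-5-{(2S)-2-methyl-7-oxo-6-[(3E)-5-oxo-3-(propan-2-yl)pent-3-en-1-yl]-2,3,4,7-tetrahydrooxepin-2-yl}pentanoate
Product: 28 sarcrassin D
Conditions: LiCl, DBU, MeCN, 1 mM (slow addition), 25 °C
Reagents that add atoms: none
Why: Intramolecular Horner–Wadsworth–Emmons olefination at high dilution closes the 14-membered ring; α-alkyl phosphonoacetates react with enals to place the ester trans to the diene carbon C2, which is the C3=C4 geometry of the target.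

**Compound list**

1 | ethyl 2-methyl-3-oxobutanoate | CCOC(=O)C(C)C(C)=O | starting material
2 | tert-butyl(2-iodoethoxy)dimethylsilane | CC(C)(C)[Si](C)(C)OCCI | starting material
3 | sodium lithium dianion of 1 | CCOC(=O)[C-](C)C(=O)[CH2-].[Na+].[Li+] | intermediate (not isolated)
4 | ethyl 6-[(tert-butyldimethylsilyl)oxy]-2-methyl-3-oxohexanoate (racemic) | CCOC(=O)C(C)C(=O)CCCO[Si](C)(C)C(C)(C)C | intermediate
5 | acrolein | C=CC=O | starting material
6 | ethyl (2R)-6-[(tert-butyldimethylsilyl)oxy]-2-methyl-3-oxo-2-(3-oxopropyl)hexanoate | CCOC(=O)[C@](C)(CCC=O)C(=O)CCCO[Si](C)(C)C(C)(C)C | intermediate (not isolated)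
7 | ethyl (1R)-3-{2-[(tert-butyldimethylsilyl)oxy]ethyl}-1-methyl-2-oxocyclohex-3-ene-1-carboxylate | O=C1C(CCO[Si](C)(C)C(C)(C)C)=CCC[C@@]1(C)C(=O)OCC | intermediate
8 | (6S)-2-{2-[(tert-butyldimethylsilyl)oxy]ethyl}-6-(hydroxymethyl)-6-methylcyclohex-2-en-1-ol (C1 epimers) | OC1C(CCO[Si](C)(C)C(C)(C)C)=CCC[C@@]1(C)CO | intermediate
9 | (1S)-3-{2-[(tert-butyldimethylsilyl)oxy]ethyl}-1-methyl-2-oxocyclohex-3-ene-1-carbaldehyde | O=C1C(CCO[Si](C)(C)C(C)(C)C)=CCC[C@@]1(C)C=O | intermediate
10 | O-diisopinocampheylboryl ether of 11 | O=C1C(CCO[Si](C)(C)C(C)(C)C)=CCC[C@@]1(C)[C@H](OB([C@H]2C[C@H]3C[C@@H]([C@@H]2C)C3(C)C)[C@H]2C[C@H]3C[C@@H]([C@@H]2C)C3(C)C)CC=C | intermediate (not isolated)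
11 | (6S)-2-{2-[(tert-butyldimethylsilyl)oxy]ethyl}-6-[(1R)-1-hydroxybut-3-en-1-yl]-6-methylcyclohex-2-en-1-one | O=C1C(CCO[Si](C)(C)C(C)(C)C)=CCC[C@@]1(C)[C@H](O)CC=C | intermediate
12 | (1R)-1-[(1S)-3-{2-[(tert-butyldimethylsilyl)oxy]ethyl}-1-methyl-2-oxocyclohex-3-en-1-yl]but-3-en-1-yl acetate | O=C1C(CCO[Si](C)(C)C(C)(C)C)=CCC[C@@]1(C)[C@H](OC(C)=O)CC=C | intermediate
13 | (1R)-1-[(1S)-3-{2-[(tert-butyldimethylsilyl)oxy]ethyl}-1-methyl-2-oxocyclohex-3-en-1-yl]-3-oxopropyl acetate | O=C1C(CCO[Si](C)(C)C(C)(C)C)=CCC[C@@]1(C)[C@H](OC(C)=O)CC=O | intermediate (not isolated)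
14 | (1R)-1-[(1S)-3-{2-[(tert-butyldimethylsilyl)oxy]ethyl}-1-methyl-2-oxocyclohex-3-en-1-yl]-3-hydroxypropyl acetate | O=C1C(CCO[Si](C)(C)C(C)(C)C)=CCC[C@@]1(C)[C@H](OC(C)=O)CCO | intermediate
15 | (1R)-3-bromo-1-[(1S)-3-{2-[(tert-butyldimethylsilyl)oxy]ethyl}-1-methyl-2-oxocyclohex-3-en-1-yl]propyl acetate | O=C1C(CCO[Si](C)(C)C(C)(C)C)=CCC[C@@]1(C)[C@H](OC(C)=O)CCBr | intermediate
16 | (1R)-3-bromo-1-[(2S)-6-{2-[(tert-butyldimethylsilyl)oxy]ethyl}-2-methyl-7-oxo-2,3,4,7-tetrahydrooxepin-2-yl]propyl acetate | CC(C)(C)[Si](C)(C)OCCC1=CCC[C@](C)(OC1=O)[C@H](OC(C)=O)CCBr | intermediate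
17 | methyl 2-(diethoxyphosphoryl)acetate | COC(=O)CP(=O)(OCC)OCC | starting material
18 | methyl (5R)-5-acetoxy-5-[(2S)-6-{2-[(tert-butyldimethylsilyl)oxy]ethyl}-2-methyl-7-oxo-2,3,4,7-tetrahydrooxepin-2-yl]-2-(diethoxyphosphoryl)pentanoate (C2 epimers) | CC(C)(C)[Si](C)(C)OCCC1=CCC[C@](C)(OC1=O)[C@H](OC(C)=O)CCC(C(=O)OC)P(=O)(OCC)OCC | intermediate
19 | methyl (5R)-5-acetoxy-5-[(2S)-6-(2-bromoethyl)-2-methyl-7-oxo-2,3,4,7-tetrahydrooxepin-2-yl]-2-(diethoxyphosphoryl)pentanoate (C2 epimers) | BrCCC1=CCC[C@](C)(OC1=O)[C@H](OC(C)=O)CCC(C(=O)OC)P(=O)(OCC)OCC | intermediate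
20 | 3-methylbut-1-yne | CC(C)C#C | starting material
21 | lithium 3-methylbut-1-yn-1-ide | CC(C)C#C[Li] | intermediate (not isolated)
22 | 4-methylpent-2-yn-1-ol | CC(C)C#CCO | intermediate
23 | sodium 2,2-bis(2-methoxyethoxy)-3-(propan-2-yl)-2,5-dihydro-1,2-oxaluminol-2-uide (cyclic vinylalanate) | CC(C)C1=CCO[Al-]1(OCCOC)OCCOC.[Na+] | intermediate (not isolated)
24 | (Z)-3-iodo-4-methylpent-2-en-1-ol | OC/C=C(\I)C(C)C | intermediate
25 | (Z)-3-iodo-4-methylpent-2-enal | O=C/C=C(\I)C(C)C | intermediate
26 | alkylzinc bromide derived from 19 | Br[Zn]CCC1=CCC[C@](C)(OC1=O)[C@H](OC(C)=O)CCC(C(=O)OC)P(=O)(OCC)OCC | intermediate (not isolated)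
27 | methyl (5R)-5-acetoxy-2-(diethoxyphosphoryl)-5-{(2S)-2-methyl-7-oxo-6-[(3E)-5-oxo-3-(propan-2-yl)pent-3-en-1-yl]-2,3,4,7-tetrahydrooxepin-2-yl}pentanoate (C2 epimers) | O=C/C=C(/C(C)C)CCC1=CCC[C@](C)(OC1=O)[C@H](OC(C)=O)CCC(C(=O)OC)P(=O)(OCC)OCC | intermediate
28 | sarcrassin D | COC(=O)/C1=C/C=C(/C(C)C)CCC2=CCC[C@](C)(OC2=O)[C@H](OC(C)=O)CC1 | target

**Step count and risks**

Total steps: 16. Longest linear sequence: 13 steps (steps 1–11, 15 and 16).

Step 9 is the most exposed. The vinylic C12 may migrate instead of C8, giving an enol lactone, or the hindered conjugated ketone may form the peracid adduct so slowly that other oxidations take over. The fallback sets out from 15. Conjugate addition of thiophenol (PhSH, Et3N) should give the β-phenylsulfanyl ketone F3. Excess mCPBA then oxidises sulfur to the sulfone and inserts oxygen into the now saturated ketone, where the tertiary C8 should outcompete the secondary, sulfone-deactivated C12, giving the sulfonyl lactone F4. DBU eliminates benzenesulfinate by an E1cB pathway and the route is rejoined at 16.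

Step 16 may suffer from oligomerisation competing with ring closure, from poor control of the C3=C4 geometry inside the forming ring, or from base-induced isomerisation of the C1=C2 enal. The fallback reverses the order of the two unions and sets out from 19. Intermolecular Horner–Wadsworth–Emmons olefination with 25 (LiCl, DBU) should give the open-chain bromo iodo dienoate F5, where no ring constraint biases the olefination and isomers can be separated. The 14-membered ring is then closed at C1–C14 by intramolecular nickel-catalysed reductive cross-electrophile coupling of the alkyl bromide with the vinyl iodide (NiI2, 4,4′-di-tert-butyl-2,2′-bipyridine, Zn, DMA, high dilution), arriving at 28.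

Step 2 may give insufficient facial discrimination of the acyclic enolate, so that C8 is formed with low enantiomeric purity, or the adduct may revert by retro-Michael cleavage before ring closure. The fallback sets out from 4 and builds the quaternary centre by palladium-catalysed asymmetric allylic alkylation instead (Pd2(dba)3, chiral trans-1,2-diaminocyclohexane bis(2-diphenylphosphinobenzamide) ligand, allyl acetate, base), giving the allylated keto ester F1. Chemoselective hydroboration–oxidation of the terminal alkene (9-BBN; NaBO3) should give the primary alcohol F2; any ketone reduced on the way is restored in the next oxidation. Dess–Martin oxidation gives 6, which is cyclised with Bn2NH·CF3CO2H as in the second stage of step 2, rejoining the route at 7.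

**Further compounds**

F1 | step 2 | ethyl (2R)-6-[(tert-butyldimethylsilyl)oxy]-2-methyl-3-oxo-2-(prop-2-en-1-yl)hexanoate | CCOC(=O)[C@](C)(CC=C)C(=O)CCCO[Si](C)(C)C(C)(C)C
F2 | step 2 | ethyl (2R)-6-[(tert-butyldimethylsilyl)oxy]-2-(3-hydroxypropyl)-2-methyl-3-oxohexanoate | CCOC(=O)[C@](C)(CCCO)C(=O)CCCO[Si](C)(C)C(C)(C)C
F3 | step 9 | (1R)-3-bromo-1-[(1S)-3-{2-[(tert-butyldimethylsilyl)oxy]ethyl}-1-methyl-2-oxo-4-(phenylsulfanyl)cyclohexyl]propyl acetate (C3/C4 epimers) | O=C1C(CCO[Si](C)(C)C(C)(C)C)C(Sc2ccccc2)CC[C@@]1(C)[C@H](OC(C)=O)CCBr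
F4 | step 9 | (1R)-3-bromo-1-[(2S)-6-{2-[(tert-butyldimethylsilyl)oxy]ethyl}-2-methyl-7-oxo-5-(phenylsulfonyl)oxepan-2-yl]propyl acetate (C5/C6 epimers) | CC(C)(C)[Si](C)(C)OCCC1C(S(=O)(=O)c2ccccc2)CC[C@](C)(OC1=O)[C@H](OC(C)=O)CCBr
F5 | step 16 | methyl (2E,4Z)-2-{(3R)-3-acetoxy-3-[(2S)-6-(2-bromoethyl)-2-methyl-7-oxo-2,3,4,7-tetrahydrooxepin-2-yl]propyl}-5-iodo-6-methylhepta-2,4-dienoate | COC(=O)/C(=C/C=C(\I)C(C)C)CC[C@@H](OC(C)=O)[C@]1(C)CCC=C(CCBr)C(=O)O1
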